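- In Sunday's closed flask at 5.00 d I read 51% intermediate and 22% product, so the fraction of the charge left as substrate was 27.0%. The number to watch in a repeat is the held share (the selectivity to intermediate): intermediate divided by all the substrate that has reacted, here 0.699.

all flasks: substrate 0.10 M; second catalyst 0.7 mol%
- Sunday's: partner 2 equiv; free catalyst 0.05 mol%; run made earlier
- Tuesday's: partner 2 equiv; free catalyst 0.075 mol%; run made earlier
- green: partner 2.00 equiv; free catalyst 0.05 mol%; a closed flask charged with all of it at once and left for 8.0 d; time 8.0 d
- red: partner 2.00 equiv (fed, over 6.40 d); free catalyst 0.05 mol%; all but partner at the start; partner goes in evenly over 6.40 d, the run ends at 8.0 d; time 8.0 d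
- amber: partner 2.00 equiv; free catalyst 0.05 mol%; one stirred flow tank at steady state, fed with the mixture as stated, mean residence time 80.0 d
- teal: partner 2.00 equiv; free catalyst 0.05 mol%; one stirred flow tank at steady state, fed with the mixture as stated, mean residence time 8.0 d

Sunday's run (percent of the substrate charged)

| time / d | intermediate / % | product / % |
|---|---|---|
| 0.417 | 6 | 5 |
| 1.25 | 18 | 12 |
| 2.00 | 29 | 15 |
| 3.00 | 39 | 18 |
| 5.00 | 51 | 22 |

Tuesday's run (percent of the substrate charged)

| time / h | intermediate / % | product / % |
|---|---|---|
| 3.00 | 4 | 0 |
| 6.00 | 7 | 2 |
| 10.0 | 12 | 8 |
| 20.0 | 20 | 9 |
| 40.0 | 34 | 19 |

(readings scatter by 2 percentage points)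

- the stated concentrations are those of everything mixed, before any reaction; amounts are the same in each set-up
- the earlier runs were read with a standard deviation of 2 percentage points
- the feed brings no volume worth counting
- the earlier runs were made in a closed, stirred flask

* the set-up with the highest amount of intermediate at the outlet or at the end, in percent of the substrate put in ("none" if the first two lie within 2 percentage points) (green / red / amber / teal / none)
* amount of intermediate at the outlet or at the end, in percent of the substrate put in, green
* amount of intermediate at the outlet or at the end, in percent of the substrate put in, red
* amount of intermediate at the outlet or at the end, in percent of the substrate put in, amber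
* amount of intermediate at the outlet or at the end, in percent of the substrate put in, teal

- I worked with the fraction left. Read as pseudo-first-order, Sunday's fraction left gave 0.262 d⁻¹. On that reading a closed flask leaves the exponential of minus that constant times the time, and a tank at steady state leaves one over one plus that constant times the residence time.
- By that reckoning the fraction left was 12.3% in green, 4.56% in amber and 32.3% in teal.
- Multiplying the reacted fraction by the held share, I committed to 61.3% for green, 66.7% for amber and 47.3% for teal, which put amber ahead of green by 5.4 percentage points, more than the margin of 2 points.
- I then turned the question round: green would overtake amber if amber's held share fell below 0.919 of green's. Amber's stay is 16.0 times the length of Sunday's run, so a slow drain of intermediate was the risk. But the share as read in Sunday's run was 0.659 at 2.00 d and 0.699 at 5.00 d, which showed no fall within readings scattered by 2 points, so I kept amber.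
- For red I took green's 61.3%, assuming that partner plays no part in the loss of substrate, which was untested because both earlier runs had 2 equiv of partner. Sunday's product stood at 5% by 0.417 d, a time shorter than the 1.60 d that red stirs after its feed ends.
- The forecast named amber, with 60% for green, 52% for red, below my figure, 66% for amber and 46% for teal, noting that “the partner order is unknown”.
- The flasks gave amber as best, with 61.6% in green, 61.6% in red, 65.2% in amber and 47.3% in teal.

    substrate + free catalyst → free catalyst + intermediate (k = 250 L mol⁻¹ h⁻¹)
    partner + second catalyst + intermediate ⇌ second catalyst + product (K = 2.80 L mol⁻¹, k = 3300 L² mol⁻² h⁻¹)

- The held share came out at 0.679 in amber and 0.670 in teal, with 4.00% and 29.4% of the substrate left. The simulated amber run shows the main reason why amber holds its intermediate: without the undoing of product into partner and intermediate on the second catalyst, amber falls from 65.2% to 0.207%. The slow dosing of partner was not what set red, which stands at 61.6% with the feed and 61.6% without it.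

Readings and results are calculated with made-up constants, noise included.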